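Ring A is disconnected at C3–C4. Ring B comes from (S)-carvone, whose stereocentre is C5, carbonyl C9 and ring methyl C12. The key step exploits the pairing of the oxygenated C3 with the gem-dimethyl carbon C4 in ring A: hydrogen-atom transfer to an isopropenyl group on C5 makes the second C4 methyl and a tertiary C4 radical, which adds to a C3 aldehyde held on the quaternary C10. One operation thus gives ring A, the C3–C4 bond and the C3 carbinol. The precursor is a 6,6-disubstituted carvone with the C10 methyl cis and a 3-oxopropyl chain trans to isopropenyl. C11, the C8 methylidene, the coumarin ether and the ester follow.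

Key step: step 4

Remark: drimane numbering is used for the decalin (C3 carbinol carbon, C4 gem-dimethyl carbon, C5 and C10 ring-fusion carbons, C8 methylidene carbon, C9 carrying C11). In these terms the target is (3R,5S,9R,10R), with O3 and C11 equatorial and a trans ring fusion, and C5 has the configuration of the stereocentre of (S)-carvone.

Step 1
Reactants: 1 (S)-carvone
Product: 3 (5S)-2,6-dimethyl-5-(prop-1-en-2-yl)cyclohex-2-en-1-one (6-methylcarvone; mixture of C6 epimers), via carvone lithium dienolate 2 (not isolated)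
Conditions: LiN(i-Pr)2, THF, −78 °C; MeI, −78 → 0 °C
Reagents that add atoms: iodomethane, CI
Why: Kinetic deprotonation of the enone by the hindered amide takes place at the α′ methylene and the cross-conjugated enolate is C-methylated (enolate alkylation); the configuration of the new centre does not matter because it is planarised again in step 2.

Step 2
Reactants: 3 6-methylcarvone; 4 3-bromo-1,1-dimethoxypropane
Product: 6 (5R,6R)-6-(3,3-dimethoxypropyl)-2,6-dimethyl-5-(prop-1-en-2-yl)cyclohex-2-en-1-one, via 6-methylcarvone lithium enolate 5 (not isolated)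
Conditions: LiN(i-Pr)2, THF, −78 → −20 °C; 4, DMPU, n-Bu4NI (cat.), −78 °C → rt
Reagents that add atoms: none
Why: Enolate alkylation of the tetrasubstituted lithium enolate builds the quaternary centre (future C10) with the electrophile entering anti to the neighbouring isopropenyl group, so the methyl ends up cis and the acetal chain trans to isopropenyl as the trans ring fusion requires; iodide catalysis and DMPU offset the low reactivity of the unactivated primary bromide.

Step 3
Reactants: 6 (5R,6R)-6-(3,3-dimethoxypropyl)-2,6-dimethyl-5-(prop-1-en-2-yl)cyclohex-2-en-1-one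
Product: 7 3-[(1R,6R)-1,3-dimethyl-2-oxo-6-(prop-1-en-2-yl)cyclohex-3-en-1-yl]propanal
Conditions: 1 M aq. HCl, THF, 0 °C → rt
Reagents that add atoms: water, O
Why: Acid-catalysed acetal hydrolysis of a dimethyl acetal is fast under conditions too mild to hydrate the isopropenyl group or start a Prins reaction, and no stereocentre is touched.

Step 4
Reactants: 7 3-[(1R,6R)-1,3-dimethyl-2-oxo-6-(prop-1-en-2-yl)cyclohex-3-en-1-yl]propanal
Product: 10 (4aR,6R,8aR)-6-hydroxy-2,5,5,8a-tetramethyl-4a,5,6,7,8,8a-hexahydronaphthalen-1(4H)-one, via tertiary C4 radical 8 (not isolated), via C3 alkoxyl radical 9 (not isolated)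
Conditions: Fe(acac)3 (30 mol %), PhSiH3 (2.5 equiv), degassed EtOH, 60 °C, Ar
Reagents that add atoms: none
Why: An iron hydride formed from Fe(acac)3, PhSiH3 and ethanol transfers a hydrogen atom to the terminal carbon of the 1,1-disubstituted alkene, which completes the gem-dimethyl group and leaves the nucleophilic tertiary radical 8 at C4; 8 adds to the aldehyde carbon and the alkoxyl radical 9 is reduced by divalent iron and protonated by the solvent. The closest known reaction type is the Fe(acac)3/PhSiH3 reductive radical cyclisation of alkenes onto ketone and aldehyde carbonyl groups. Ring A closes in the 6-exo-trig mode through a chair-like transition state built on the trans-diequatorial C5 and C10 substituents of ring B, so the trans ring fusion is inherited from step 2. The one new stereocentre, C3, is controlled by that chair: the carbonyl oxygen should sit pseudo-equatorial, away from the axial hydrogens on C1 and C5, which gives the equatorial alcohol cis to the C10 methyl. The step needs hydrogen-atom transfer to the isopropenyl group in the presence of the enone, which the substrate secures because the electron-poor trisubstituted C7=C8 bond is a much slower acceptor and lies too close to C4 for any ring closure, and it needs reduction of 9 to outrun ring opening, which the iron redox cycle provides.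

Step 5
Reactants: 10 (4aR,6R,8aR)-6-hydroxy-2,5,5,8a-tetramethyl-4a,5,6,7,8,8a-hexahydronaphthalen-1(4H)-one
Product: 11 (4aR,6R,8aR)-6-{[tert-butyl(dimethyl)silyl]oxy}-2,5,5,8a-tetramethyl-4a,5,6,7,8,8a-hexahydronaphthalen-1(4H)-one
Conditions: TBSOTf, 2,6-lutidine, CH2Cl2, −78 → 0 °C
Reagents that add atoms: tert-butyldimethylsilyl trifluoromethanesulfonate, CC(C)(C)[Si](C)(C)OS(=O)(=O)C(F)(F)F
Why: O-Silylation with a silyl triflate and a non-nucleophilic base is the standard way to protect a hindered secondary alcohol next to a quaternary carbon, and the enone is not enolised by 2,6-lutidine at low temperature.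

Step 6
Reactants: 11 (4aR,6R,8aR)-6-{[tert-butyl(dimethyl)silyl]oxy}-2,5,5,8a-tetramethyl-4a,5,6,7,8,8a-hexahydronaphthalen-1(4H)-one
Product: 13 (4aR,6R,8aR)-6-{[tert-butyl(dimethyl)silyl]oxy}-2,5,5,8a-tetramethyl-3,4,4a,5,6,7,8,8a-octahydronaphthalen-1-yl trifluoromethanesulfonate, via lithium C9 enolate 12 (not isolated)
Conditions: LiBH(s-Bu)3, THF, −78 °C; PhNTf2, −78 °C → rt
Reagents that add atoms: N-phenylbis(trifluoromethanesulfonimide), O=S(=O)(N(c1ccccc1)S(=O)(=O)C(F)(F)F)C(F)(F)F
Why: The bulky borohydride adds hydride to C7 in conjugate fashion, as it does with carvone itself, and the regiodefined C9 enolate is O-triflated in the same flask (conjugate reduction with enolate trapping), which fixes the double bond at C8=C9 without creating a stereocentre.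

Step 7
Reactants: 13 (4aR,6R,8aR)-6-{[tert-butyl(dimethyl)silyl]oxy}-2,5,5,8a-tetramethyl-3,4,4a,5,6,7,8,8a-octahydronaphthalen-1-yl trifluoromethanesulfonate
Product: 14 methyl (4aS,6R,8aR)-6-{[tert-butyl(dimethyl)silyl]oxy}-2,5,5,8a-tetramethyl-3,4,4a,5,6,7,8,8a-octahydronaphthalene-1-carboxylate
Conditions: Pd(OAc)2 (5 mol %), PPh3 (10 mol %), CO (1 atm), MeOH, Et3N, DMF, 60 °C
Reagents that add atoms: carbon monoxide, [C-]#[O+]; methanol, CO
Why: Palladium-catalysed methoxycarbonylation of an enol triflate (oxidative addition to zerovalent palladium, CO insertion, methanolysis) installs C11 on C9 and tolerates the silyl ether.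

Step 8
Reactants: 14 methyl (4aS,6R,8aR)-6-{[tert-butyl(dimethyl)silyl]oxy}-2,5,5,8a-tetramethyl-3,4,4a,5,6,7,8,8a-octahydronaphthalene-1-carboxylate
Product: 16 methyl (1R,4aS,6R,8aR)-6-{[tert-butyl(dimethyl)silyl]oxy}-5,5,8a-trimethyl-2-methylidenedecahydronaphthalene-1-carboxylate, via lithium ester dienolate 15 (not isolated)
Conditions: LiN(i-Pr)2, THF/HMPA, −78 °C; AcOH, −78 °C
Reagents that add atoms: none
Why: Deconjugative protonation: the amide removes a γ-hydrogen from the C12 methyl, which lies syn to the ester across C8=C9, and the extended enolate is protonated kinetically at the α-carbon C9 on the face opposite the axial C10 methyl, which gives the exocyclic methylidene and places C11 equatorial.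

Step 9
Reactants: 16 methyl (1R,4aS,6R,8aR)-6-{[tert-butyl(dimethyl)silyl]oxy}-5,5,8a-trimethyl-2-methylidenedecahydronaphthalene-1-carboxylate
Product: 17 [(1R,4aS,6R,8aR)-6-{[tert-butyl(dimethyl)silyl]oxy}-5,5,8a-trimethyl-2-methylidenedecahydronaphthalen-1-yl]methanol
Conditions: LiAlH4, Et2O, 0 °C
Reagents that add atoms: none
Why: Hydride reduction of the ester to the primary alcohol does not epimerise C9 or move the double bond, and the silyl ether and the alkene are inert to it.

Step 10
Reactants: 17 [(1R,4aS,6R,8aR)-6-{[tert-butyl(dimethyl)silyl]oxy}-5,5,8a-trimethyl-2-methylidenedecahydronaphthalen-1-yl]methanol; 18 umbelliferone (7-hydroxy-2H-chromen-2-one)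
Product: 19 7-{[(1R,4aS,6R,8aR)-6-{[tert-butyl(dimethyl)silyl]oxy}-5,5,8a-trimethyl-2-methylidenedecahydronaphthalen-1-yl]methoxy}-2H-chromen-2-one
Conditions: PPh3, DIAD, THF, 0 °C → rt
Reagents that add atoms: none
Why: Mitsunobu etherification joins the primary C11 alcohol to the acidic phenol of the coumarin under neutral conditions; the reacting carbon is not stereogenic and C9 is untouched.

Step 11
Reactants: 19 7-{[(1R,4aS,6R,8aR)-6-{[tert-butyl(dimethyl)silyl]oxy}-5,5,8a-trimethyl-2-methylidenedecahydronaphthalen-1-yl]methoxy}-2H-chromen-2-one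
Product: 20 7-{[(1R,4aS,6R,8aR)-6-hydroxy-5,5,8a-trimethyl-2-methylidenedecahydronaphthalen-1-yl]methoxy}-2H-chromen-2-one
Conditions: n-Bu4NF, THF, rt → 50 °C
Reagents that add atoms: none
Why: Fluoride-induced desilylation cleaves only the Si–O bond and leaves the aryl ether, the lactone and the exocyclic alkene intact.

Step 12
Reactants: 20 7-{[(1R,4aS,6R,8aR)-6-hydroxy-5,5,8a-trimethyl-2-methylidenedecahydronaphthalen-1-yl]methoxy}-2H-chromen-2-one; 21 3-methylbutanoyl chloride (isovaleryl chloride)
Product: 22 7-{[(1R,4aS,6R,8aR)-5,5,8a-trimethyl-2-methylidene-6-(3-methylbutanoyloxy)decahydronaphthalen-1-yl]methoxy}-2H-chromen-2-one (target CNP0295317.1)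
Conditions: pyridine, DMAP (cat.), CH2Cl2, 0 °C → rt
Reagents that add atoms: none
Why: DMAP-catalysed acylation esterifies the equatorial C3 alcohol with retention, since the C3–O bond is not broken.

Compound list
1 | (S)-carvone, (5S)-2-methyl-5-(prop-1-en-2-yl)cyclohex-2-en-1-one | CC1=CC[C@@H](CC1=O)C(C)=C | starting material
2 | carvone lithium dienolate (cross-conjugated α′-enolate) | CC1=CC[C@@H](C=C1O[Li])C(C)=C | intermediate (not isolated)
3 | (5S)-2,6-dimethyl-5-(prop-1-en-2-yl)cyclohex-2-en-1-one (6-methylcarvone; C6 epimers) | CC1=CC[C@@H](C(C)C1=O)C(C)=C | intermediate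
4 | 3-bromo-1,1-dimethoxypropane | COC(CCBr)OC | starting material
5 | 6-methylcarvone lithium enolate (tetrasubstituted) | CC1=CC[C@@H](C(C)=C1O[Li])C(C)=C | intermediate (not isolated)
6 | (5R,6R)-6-(3,3-dimethoxypropyl)-2,6-dimethyl-5-(prop-1-en-2-yl)cyclohex-2-en-1-one | COC(OC)CC[C@@]1(C)C(=O)C(C)=CC[C@@H]1C(C)=C | intermediate
7 | 3-[(1R,6R)-1,3-dimethyl-2-oxo-6-(prop-1-en-2-yl)cyclohex-3-en-1-yl]propanal | O=CCC[C@@]1(C)C(=O)C(C)=CC[C@@H]1C(C)=C | intermediate
8 | tertiary C4 radical (2-propyl radical on C5 of ring B; aldehyde chain intact) | O=CCC[C@@]1(C)C(=O)C(C)=CC[C@@H]1[C](C)C | intermediate (not isolated)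
9 | C3 alkoxyl radical of the closed decalin | [O][C@@H]1CC[C@@]2(C)C(=O)C(C)=CC[C@@H]2C1(C)C | intermediate (not isolated)
10 | (4aR,6R,8aR)-6-hydroxy-2,5,5,8a-tetramethyl-4a,5,6,7,8,8a-hexahydronaphthalen-1(4H)-one | O[C@@H]1CC[C@@]2(C)C(=O)C(C)=CC[C@@H]2C1(C)C | intermediate
11 | (4aR,6R,8aR)-6-{[tert-butyl(dimethyl)silyl]oxy}-2,5,5,8a-tetramethyl-4a,5,6,7,8,8a-hexahydronaphthalen-1(4H)-one | CC(C)(C)[Si](C)(C)O[C@@H]1CC[C@@]2(C)C(=O)C(C)=CC[C@@H]2C1(C)C | intermediate
12 | lithium C9 enolate (C8=C9) of the conjugate-reduced ketone | CC(C)(C)[Si](C)(C)O[C@@H]1CC[C@@]2(C)C(O[Li])=C(C)CC[C@@H]2C1(C)C | intermediate (not isolated)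
13 | (4aR,6R,8aR)-6-{[tert-butyl(dimethyl)silyl]oxy}-2,5,5,8a-tetramethyl-3,4,4a,5,6,7,8,8a-octahydronaphthalen-1-yl trifluoromethanesulfonate | CC(C)(C)[Si](C)(C)O[C@@H]1CC[C@@]2(C)C(OS(=O)(=O)C(F)(F)F)=C(C)CC[C@@H]2C1(C)C | intermediate
14 | methyl (4aS,6R,8aR)-6-{[tert-butyl(dimethyl)silyl]oxy}-2,5,5,8a-tetramethyl-3,4,4a,5,6,7,8,8a-octahydronaphthalene-1-carboxylate | CC(C)(C)[Si](C)(C)O[C@@H]1CC[C@@]2(C)C(C(=O)OC)=C(C)CC[C@@H]2C1(C)C | intermediate
15 | lithium ester dienolate (C9=C11 and C8=C12) | CC(C)(C)[Si](C)(C)O[C@@H]1CC[C@@]2(C)C(=C(OC)O[Li])C(=C)CC[C@@H]2C1(C)C | intermediate (not isolated)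
16 | methyl (1R,4aS,6R,8aR)-6-{[tert-butyl(dimethyl)silyl]oxy}-5,5,8a-trimethyl-2-methylidenedecahydronaphthalene-1-carboxylate | C=C1CC[C@@H]2C(C)(C)[C@H](O[Si](C)(C)C(C)(C)C)CC[C@@]2(C)[C@@H]1C(=O)OC | intermediate
17 | [(1R,4aS,6R,8aR)-6-{[tert-butyl(dimethyl)silyl]oxy}-5,5,8a-trimethyl-2-methylidenedecahydronaphthalen-1-yl]methanol | C=C1CC[C@@H]2C(C)(C)[C@H](O[Si](C)(C)C(C)(C)C)CC[C@@]2(C)[C@@H]1CO | intermediate
18 | umbelliferone, 7-hydroxy-2H-chromen-2-one | O=c1ccc2ccc(O)cc2o1 | starting material
19 | 7-{[(1R,4aS,6R,8aR)-6-{[tert-butyl(dimethyl)silyl]oxy}-5,5,8a-trimethyl-2-methylidenedecahydronaphthalen-1-yl]methoxy}-2H-chromen-2-one | C=C1CC[C@@H]2C(C)(C)[C@H](O[Si](C)(C)C(C)(C)C)CC[C@@]2(C)[C@@H]1COc1ccc2ccc(=O)oc2c1 | intermediate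
20 | 7-{[(1R,4aS,6R,8aR)-6-hydroxy-5,5,8a-trimethyl-2-methylidenedecahydronaphthalen-1-yl]methoxy}-2H-chromen-2-one | C=C1CC[C@@H]2C(C)(C)[C@H](O)CC[C@@]2(C)[C@@H]1COc1ccc2ccc(=O)oc2c1 | intermediate
21 | 3-methylbutanoyl chloride (isovaleryl chloride) | CC(C)CC(Cl)=O | starting material
22 | 7-{[(1R,4aS,6R,8aR)-5,5,8a-trimethyl-2-methylidene-6-(3-methylbutanoyloxy)decahydronaphthalen-1-yl]methoxy}-2H-chromen-2-one | C=C1CC[C@@H]2C(C)(C)[C@H](OC(=O)CC(C)C)CC[C@@]2(C)[C@@H]1COc1ccc2ccc(=O)oc2c1 | target

Total step count: 12 steps.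
Longest linear sequence: 12 steps, from (S)-carvone 1 to 22.

Steps most likely to fail

Step 4. The addition of the C4 radical to the aldehyde may show poor facial selectivity, with part of the material closing through the arrangement that puts the oxygen pseudo-axial, so that the axial C3 alcohol accompanies 10. The fallback sets out from 7 and comes back at 10. The ring closure would be run as in step 4 and the product taken on as the mixture of 10 and its axial epimer (4aR,6S,8aR)-6-hydroxy-2,5,5,8a-tetramethyl-4a,5,6,7,8,8a-hexahydronaphthalen-1(4H)-one F1. Oxidation of the mixture with Dess–Martin periodinane in CH2Cl2 would converge both on (4aR,8aR)-2,5,5,8a-tetramethyl-4,4a,5,7,8,8a-hexahydronaphthalene-1,6-dione F2. NaBH4 in MeOH/CH2Cl2 at −78 °C should then reduce the saturated C3 ketone in preference to the conjugated C9 ketone, which is flanked by the quaternary C10. Hydride should enter axially, on the face away from the axial C4 methyl, and return the equatorial alcohol 10. C3 is then set by ketone reduction and not by the radical addition.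

Step 8. Deprotonation may take a ring hydrogen from C7 in competition with the C12 methyl, or the extended enolate may be reprotonated at its γ-carbon, which would give the endocyclic alkene isomer or return 14. The fallback sets out from 14 and comes back at 16. It is a photochemical deconjugation: irradiation of 14 at 254 nm in hexane containing a catalytic amine base should move a hydrogen from the syn γ-methyl C12 to the excited ester carbonyl (a 1,5-hydrogen shift that only the methyl group can reach) and give the photodienol methyl ketene hemiacetal F3. Base-mediated reketonisation of F3 by protonation at C9, again from the face opposite the axial C10 methyl, would give 16.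

Step 2. Substitution at the unactivated primary bromide by the hindered tetrasubstituted enolate may be slow, which leaves room for proton exchange, O-alkylation and loss of HBr from 4. The fallback sets out from 3 and comes back at 7. The enolate 5 would be formed as before and alkylated with allyl bromide, a far more reactive electrophile that should also enter anti to isopropenyl, to give (5R,6R)-2,6-dimethyl-6-(prop-2-en-1-yl)-5-(prop-1-en-2-yl)cyclohex-2-en-1-one F4. Hydroboration with disiamylborane in THF at 0 °C should select the monosubstituted alkene over the 1,1-disubstituted isopropenyl group, the enone alkene and the hindered ketone. Oxidation of the borane with NaBO3·4H2O, which spares the enone, would give (5R,6R)-6-(3-hydroxypropyl)-2,6-dimethyl-5-(prop-1-en-2-yl)cyclohex-2-en-1-one F5. Dess–Martin oxidation of F5 would then give the aldehyde 7, so that the acetal hydrolysis of step 3 is not needed.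

Further compounds
F1 | step 4 | (4aR,6S,8aR)-6-hydroxy-2,5,5,8a-tetramethyl-4a,5,6,7,8,8a-hexahydronaphthalen-1(4H)-one | O[C@H]1CC[C@@]2(C)C(=O)C(C)=CC[C@@H]2C1(C)C
F2 | step 4 | (4aR,8aR)-2,5,5,8a-tetramethyl-4,4a,5,7,8,8a-hexahydronaphthalene-1,6-dione | O=C1CC[C@@]2(C)C(=O)C(C)=CC[C@@H]2C1(C)C
F3 | step 8 | photodienol (methyl ketene hemiacetal) of 14 with exocyclic C8 methylidene | CC(C)(C)[Si](C)(C)O[C@@H]1CC[C@@]2(C)C(=C(O)OC)C(=C)CC[C@@H]2C1(C)C
F4 | step 2 | (5R,6R)-2,6-dimethyl-6-(prop-2-en-1-yl)-5-(prop-1-en-2-yl)cyclohex-2-en-1-one | C=CC[C@@]1(C)C(=O)C(C)=CC[C@@H]1C(C)=C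
F5 | step 2 | (5R,6R)-6-(3-hydroxypropyl)-2,6-dimethyl-5-(prop-1-en-2-yl)cyclohex-2-en-1-one | OCCC[C@@]1(C)C(=O)C(C)=CC[C@@H]1C(C)=C
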